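**Retrosynthetic overview**
1. Locants: ring A is the monophenol ring (C1 OH, C3 ether O, C5 chain). Ring B is the dihydroxy ring (C1' chain, C3'/C5' OH, C4' ether O). The chain runs from C1 (carbinol, on C1') to C14 (on C5).
2. Endgame: the C1 stereocentre is set last by asymmetric transfer hydrogenation of the triphenolic macrocyclic ketone. That ketone comes from O-demethylation and, before it, from a late benzylic C–H oxidation of a macrocycle whose bridge is a bare (CH2)14 chain.
3. Key disconnections: C5–C14 and C1'–C1, leading to a bromo/chloro diaryl ether and commercial tetradeca-1,13-diene. In one flask the diene is hydroborated at both ends, coupled at C1'–Br, then closed at C5–Cl (B-alkyl Suzuki–Miyaura); the C5–C14 bond closes the ring.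
4. Order of rings: rings A and B are bought and joined by an Ullmann ether synthesis. The 22-membered macrocycle is the only ring made, and it is made in the key step.
5. Enabling feature: the bridge is an unbranched C14 chain held only by its two terminal carbons, C14 on C5 of ring A and C1 on C1' of ring B. Each anchor carbon lies between two aromatic C–H positions, so the bridge is the skeleton of an alpha,omega-diene and both anchors are open to palladium. The chain ends differ only in the C1 hydroxyl; C1 is para to the ether oxygen on C4', whereas C14 is meta to both oxygens of ring A, so this oxygen can be added after ring closure.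

Key step: step 2

Assumption: compounds 1, 2 and 4 are taken as catalogue chemicals.

Step 1
Reactants: 1 4-bromo-2,6-dimethoxyphenol; 2 1-chloro-3-iodo-5-methoxybenzene
Product: 3 5-bromo-2-(3-chloro-5-methoxyphenoxy)-1,3-dimethoxybenzene
Conditions: 2 (1.2 equiv), CuI (10 mol %), picolinic acid (20 mol %), K3PO4 (2 equiv), DMSO, 80 °C, N2
Reagents that add atoms: none
Why: Ullmann diaryl ether synthesis with a picolinate-ligated copper catalyst, a system suited to di-ortho-substituted phenols: the C–I bond of 2 should react well ahead of the C–Br bonds of 1 and 3 and of the C–Cl bond, the slight excess of 2 keeps it so, and the inert atmosphere protects the oxidation-prone phenoxide.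

Step 2
Reactants: 3 5-bromo-2-(3-chloro-5-methoxyphenoxy)-1,3-dimethoxybenzene; 4 tetradeca-1,13-diene
Product: 7 deoxy macrocycle tri-O-methyl ether, via bis-borane 5 (not isolated), via chloro borane 6 (not isolated)
Conditions: (a) 4 (1.5 equiv), 9-BBN-H (3.1 equiv), THF, 0 °C to rt; (b) 3, PdCl2(dppf) (5 mol %), 3 M aq K3PO4, THF, 50 °C; (c) syringe pump (16 h) into Pd(OAc)2 (10 mol %), SPhos (20 mol %), K3PO4, THF/H2O, 65 °C, 1 mM final
Reagents that add atoms: none
Why: 9-BBN-H adds anti-Markovnikov to both vinyl groups of 4 to give 5, and PdCl2(dppf), which inserts into the C1'–Br bond of ring B but not into an aryl chloride, joins one boron-bearing terminus (C1) to ring B by oxidative addition, transmetalation of the hydroxyborate and reductive elimination, giving 6. On slow addition to SPhos-ligated zerovalent palladium the C5–Cl bond of ring A undergoes oxidative addition, the tethered B-alkyl hydroxyborate transmetalates within the same molecule, and reductive elimination forms the C5–C14 bond. The closest known reaction types are the bis-hydroboration of alpha,omega-dienes followed by twofold B-alkyl Suzuki–Miyaura coupling with dihaloarenes to give [n]cyclophanes, and the B-alkyl Suzuki–Miyaura macrocyclisation of omega-boryl aryl halides. The one ring closed is the 22-membered macrocycle, by end-to-end closure of a saturated, strain-free fourteen-carbon tether between the meta-linked ring A and the para-linked ring B, and no stereocentre is formed. The step needs the order ring B first and ring A last, which the bromide/chloride pair and the change of ligand secure, and it needs ring closure to beat chain growth, which is served by the moderate excess of cheap 5 in stage b (against 2:1 adducts), the high dilution in stage c, and an aryl-palladium chloride that has no beta-hydrogen and can wait for a slow transmetalation. Both anchor carbons carry two ortho hydrogens, so the methoxy groups hinder neither the oxidative addition nor the reductive elimination.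

Step 3
Reactants: 7 deoxy macrocycle tri-O-methyl ether
Product: 9 macrocyclic C1 ketone tri-O-methyl ether, via racemic C1 alcohol 8 (not isolated)
Conditions: DDQ (3 equiv), 1,4-dioxane/H2O (9:1), rt to 60 °C
Reagents that add atoms: water (O)
Why: DDQ benzylic oxidation of a para-oxygenated alkylarene: DDQ should abstract hydride from C1 because only there is the cation stabilised by a lone pair of the para ether oxygen on C4', whereas C14 is meta to both oxygens of ring A and gains nothing, water traps the cation to 8, the alpha-hydroxy C–H of 8 is the better hydride donor and is oxidised on to 9, and the new carbonyl group deactivates ring B so that the oxidation stops there.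

Step 4
Reactants: 9 macrocyclic C1 ketone tri-O-methyl ether
Product: 10 macrocyclic C1 ketone with three free phenols
Conditions: BBr3 (6 equiv), CH2Cl2, −78 °C to rt; then H2O
Reagents that add atoms: none
Why: Lewis acid mediated aryl methyl ether cleavage: each methoxy oxygen binds boron and bromide removes the methyl group by SN2, whereas the diaryl ether offers no sp3 carbon and the aryl ketone binds BBr3 only reversibly, and doing this at the ketone level means that no ionisable benzylic alcohol ever meets a Lewis acid.

Step 5
Reactants: 10 macrocyclic C1 ketone with three free phenols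
Product: 11 gravicycle
Conditions: RuCl[(R,R)-TsDPEN](p-cymene) (2 mol %), HCO2H/Et3N (5:2), DMF, 40 °C
Reagents that add atoms: none
Why: Noyori asymmetric transfer hydrogenation: the ruthenium hydride delivers hydride and the ligand N–H proton through a six-membered outer-sphere transition state in which ring B lies next to the p-cymene ligand (CH/pi attraction), so the (R,R) catalyst should give the (R)-carbinol as with other aryl n-alkyl ketones, the acidic medium keeps the three phenols (all meta to or remote from the carbonyl) protonated, and no later step can scramble the centre.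

**Compound list**
1 | 4-bromo-2,6-dimethoxyphenol | COc1cc(Br)cc(OC)c1O | starting material
2 | 1-chloro-3-iodo-5-methoxybenzene | COc1cc(Cl)cc(I)c1 | starting material
3 | 5-bromo-2-(3-chloro-5-methoxyphenoxy)-1,3-dimethoxybenzene (Br on C1' of ring B, Cl on C5 of ring A) | COc1cc(Cl)cc(Oc2c(OC)cc(Br)cc2OC)c1 | intermediate
4 | tetradeca-1,13-diene | C=CCCCCCCCCCCCC=C | starting material
5 | 1,14-bis(9-borabicyclo[3.3.1]nonan-9-yl)tetradecane | C1CC2CCCC(C1)B2CCCCCCCCCCCCCCB1C2CCCC1CCC2 | intermediate
6 | 9-{14-[4-(3-chloro-5-methoxyphenoxy)-3,5-dimethoxyphenyl]tetradecyl}-9-borabicyclo[3.3.1]nonane | COc1cc(Cl)cc(Oc2c(OC)cc(CCCCCCCCCCCCCCB3C4CCCC3CCC4)cc2OC)c1 | intermediate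
7 | deoxy macrocycle tri-O-methyl ether: 22-membered diaryl ether cyclophane, (CH2)14 bridge from C5 of ring A (C1 OMe) to C1' of ring B (C3', C5' OMe) | COc1cc2cc(c1)Oc1c(OC)cc(cc1OC)CCCCCCCCCCCCCC2 | intermediate
8 | racemic C1 alcohol of 7 | COc1cc2cc(c1)Oc1c(OC)cc(cc1OC)C(O)CCCCCCCCCCCCC2 | intermediate
9 | macrocyclic C1 ketone tri-O-methyl ether | COc1cc2cc(c1)Oc1c(OC)cc(cc1OC)C(=O)CCCCCCCCCCCCC2 | intermediate
10 | macrocyclic C1 ketone with free OH on C1, C3' and C5' | Oc1cc2cc(c1)Oc1c(O)cc(cc1O)C(=O)CCCCCCCCCCCCC2 | intermediate
11 | gravicycle, (R) at C1 | Oc1cc2cc(c1)Oc1c(O)cc(cc1O)[C@H](O)CCCCCCCCCCCCC2 | target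

**Step count and weak points**

Total steps: 5. Longest linear sequence: 5 steps (from 1 or 2 to 11).

**Step 3.**
- What may go wrong: the two methoxy groups next to the C4' oxygen twist the aryloxy group out of the plane of ring B, so hydride abstraction from C1 may be too slow. The cation may also lose a proton from C2 to a styrene that is oxidised further.
- Fallback (sets out from 3, comes back at 9): the C1 oxygen is brought in with the chain instead of by C–H oxidation. 11-Bromoundecanoic acid and allylmagnesium bromide (Li2CuCl4 cat, THF, −20 °C) give tetradec-13-enoic acid F1. 1,1'-Carbonyldiimidazole and MeNHOMe·HCl turn it into the Weinreb amide N-methoxy-N-methyltetradec-13-enamide F2. Bromine–lithium exchange on 3 (n-BuLi, THF, −78 °C, chloride untouched) gives aryllithium F3, which F2 acylates to alkenyl ketone F4. Ethylene glycol, TsOH and toluene (Dean–Stark) give dioxolane F5, which masks the ketone against the borane. 9-BBN-H gives borane F6, and slow addition to Pd(OAc)2/SPhos/K3PO4 closes the same C5–C14 bond to macrocyclic dioxolane F7. Aqueous HCl/THF then frees 9.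

**Step 2.**
- What may go wrong: chain growth, through 2:1 adducts of 3 with 5 in stage b and through capture of the ring A aryl-palladium species by surplus 5 in stage c.
- Fallback (sets out from 3 and 4, comes back at 6 and then 7): the closure is made strictly unimolecular. Diene 4 in fourfold excess is hydroborated with one equivalent of 9-BBN-H to mono-borane F8. This is coupled with 3 at C1'–Br (PdCl2(dppf), aq K3PO4, THF), and the alkenyl aryl chloride F9 is isolated and freed from surplus 4 by chromatography. 9-BBN-H then gives 6 as the only borane in the flask, and slow addition to Pd(OAc)2/SPhos/K3PO4 closes the ring to 7.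

**Step 1.**
- What may go wrong: sluggish coupling of the di-ortho-substituted phenoxide, and competing copper insertion into the C–Br bond of 1 or 3, which leads to oligomeric ethers.
- Fallback (sets out from 1 and 2, comes back at 3): metal-free O-arylation with a diaryliodonium salt. 2 is oxidised with mCPBA/TsOH·H2O in MeCN and trapped with 1,3,5-trimethoxybenzene to give iodonium tosylate F10. With 1 and K2CO3 in toluene at 60 °C, ligand coupling at trivalent iodine should transfer the less electron-rich 3-chloro-5-methoxyphenyl group to the phenoxide oxygen. This gives 3 without touching either halogen.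

**Further compounds**
F1 | step 3 | tetradec-13-enoic acid | OC(=O)CCCCCCCCCCCC=C
F2 | step 3 | N-methoxy-N-methyltetradec-13-enamide | CON(C)C(=O)CCCCCCCCCCCC=C
F3 | step 3 | [4-(3-chloro-5-methoxyphenoxy)-3,5-dimethoxyphenyl]lithium | [Li]c1cc(OC)c(Oc2cc(Cl)cc(OC)c2)c(OC)c1
F4 | step 3 | 1-[4-(3-chloro-5-methoxyphenoxy)-3,5-dimethoxyphenyl]tetradec-13-en-1-one | COc1cc(Cl)cc(Oc2c(OC)cc(cc2OC)C(=O)CCCCCCCCCCCC=C)c1
F5 | step 3 | 2-[4-(3-chloro-5-methoxyphenoxy)-3,5-dimethoxyphenyl]-2-(tridec-12-en-1-yl)-1,3-dioxolane | COc1cc(Cl)cc(Oc2c(OC)cc(cc2OC)C3(CCCCCCCCCCCC=C)OCCO3)c1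
F6 | step 3 | 9-BBN adduct of F5 (boron on the terminal carbon C14) | COc1cc(Cl)cc(Oc2c(OC)cc(cc2OC)C3(CCCCCCCCCCCCCB4C5CCCC4CCC5)OCCO3)c1
F7 | step 3 | ethylene ketal of 9 (macrocyclic dioxolane) | COc1cc2cc(c1)Oc1c(OC)cc(cc1OC)C1(OCCO1)CCCCCCCCCCCCC2
F8 | step 2 | 9-(tetradec-13-en-1-yl)-9-borabicyclo[3.3.1]nonane | C=CCCCCCCCCCCCCB1C2CCCC1CCC2
F9 | step 2 | 2-(3-chloro-5-methoxyphenoxy)-1,3-dimethoxy-5-(tetradec-13-en-1-yl)benzene | COc1cc(Cl)cc(Oc2c(OC)cc(CCCCCCCCCCCCC=C)cc2OC)c1
F10 | step 1 | (3-chloro-5-methoxyphenyl)(2,4,6-trimethoxyphenyl)iodonium 4-methylbenzenesulfonate | COc1cc(Cl)cc([I+]c2c(OC)cc(OC)cc2OC)c1.Cc1ccc(cc1)S(=O)(=O)[O-]
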